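**Retrosynthetic overview**
- The target is the hepta-O-silyl ether of itself after one global desilylation; all three stereocentres are already present in that ether.
- The strategy rests on ring C (O1, C2, C3, C4, C4a, C8a): O1 and C4 both sit on ring A (at C8a and C4a), which is a salicylaldehyde, and C2–C3–O3 carries ring B and the gallate, which is the (E)-enol gallate of (3,4-dihydroxyphenyl)acetaldehyde.
- Ring C is therefore cut at C3–C4 and O1–C2 and formed in one chiral-acid-catalysed hetero-[4+2] annulation of the silylated salicylaldehyde with the silylated (E)-enol gallate.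
- The enol gallate is cut at its vinyl C–O bond into an (E)-alkenylboronic acid (from 3,4-dihydroxybenzaldehyde by silylation, boron–Wittig olefination and pinacol removal) and silylated gallic acid, joined by stereoretentive copper-catalysed C–O coupling.
- Rings A, B and the galloyl ring are bought; ring C is the only ring made, in the penultimate step.

Key step: step 7

Assumption: the sense of induction of the phosphoramide in step 7 cannot be predicted with confidence; the catalyst is used as the enantiomer that the first runs show to be the one leading to (2R,3S,4S). TBS = tert-butyldimethylsilyl.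

**Step 1**
Reactants: 1 2,4,6-trihydroxybenzaldehyde
Product: 2 2-hydroxy-4,6-bis(tert-butyldimethylsilyloxy)benzaldehyde
Conditions: TBSCl (2.05 equiv), imidazole (2.5 equiv), CH2Cl2–DMF, 0 °C
Reagents that add atoms: tert-butyldimethylsilyl chloride, CC(C)(C)[Si](C)(C)Cl
Why: Chemoselective phenol O-silylation (Corey TBSCl/imidazole protocol): the 4-OH and one of the two equivalent ortho hydroxyls react, after which the last ortho hydroxyl is locked in a hydrogen bond to the formyl oxygen and is the slowest to silylate, so two equivalents of TBSCl should stop at 2.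

**Step 2**
Reactants: 3 gallic acid
Product: 5 3,4,5-tris(tert-butyldimethylsilyloxy)benzoic acid, via tetrasilylated silyl ester 4 (not isolated)
Conditions: TBSCl (4.4 equiv), imidazole (9 equiv), DMF, rt; then AcOH–THF–H2O (3:1:1), rt
Reagents that add atoms: tert-butyldimethylsilyl chloride, CC(C)(C)[Si](C)(C)Cl
Why: Exhaustive silylation followed by selective solvolysis: a silyl carboxylate is hydrolysed by aqueous acetic acid far faster than aryl silyl ethers, so acid 5 should be released with its three phenol ethers intact.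

**Step 3**
Reactants: 6 3,4-dihydroxybenzaldehyde
Product: 7 3,4-bis(tert-butyldimethylsilyloxy)benzaldehyde
Conditions: TBSCl (2.3 equiv), imidazole (4.5 equiv), DMF, rt
Reagents that add atoms: tert-butyldimethylsilyl chloride, CC(C)(C)[Si](C)(C)Cl
Why: Standard phenol O-silylation of two free, unhindered hydroxyls; the aldehyde is untouched.

**Step 4**
Reactants: 7 3,4-bis(tert-butyldimethylsilyloxy)benzaldehyde
Product: 8 (E)-2-{2-[3,4-bis(tert-butyldimethylsilyloxy)phenyl]ethenyl}-4,4,5,5-tetramethyl-1,3,2-dioxaborolane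
Conditions: bis(pinacolatoboryl)methane (1.2 equiv), lithium 2,2,6,6-tetramethylpiperidide (LiTMP, purchased solution, 1.2 equiv), THF, 0 °C; then 7, −78 °C → rt
Reagents that add atoms: bis(4,4,5,5-tetramethyl-1,3,2-dioxaborolan-2-yl)methane, CC1(C)OB(CB2OC(C)(C)C(C)(C)O2)OC1(C)C
Why: Boron–Wittig olefination: the lithiated gem-diboronate adds to the aldehyde and the adduct loses a borate by syn elimination, which gives the (E)-alkenylboronate with high selectivity for aromatic aldehydes; the base is consumed at low temperature, so the aryl silyl ethers should survive, which a carbonate/methanol alkyne homologation would not guarantee.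

**Step 5**
Reactants: 8 (E)-alkenyl pinacol boronate
Product: 9 (E)-2-[3,4-bis(tert-butyldimethylsilyloxy)phenyl]ethenylboronic acid
Conditions: NaIO4 (3 equiv), NH4OAc (3 equiv), acetone–H2O (1:1), rt
Reagents that add atoms: water, O
Why: Oxidative pinacol removal: periodate cleaves the pinacol released in the hydrolysis equilibrium and drives the ester to the boronic acid at neutral pH without touching the alkene geometry or the silyl ethers; the boronic acid is chosen because a trifluoroborate would need KHF2, which strips aryl silyl ethers.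

**Step 6**
Reactants: 5 3,4,5-tris(tert-butyldimethylsilyloxy)benzoic acid; 9 (E)-alkenylboronic acid (1.5 equiv)
Product: 10 (E)-2-[3,4-bis(tert-butyldimethylsilyloxy)phenyl]ethenyl 3,4,5-tris(tert-butyldimethylsilyloxy)benzoate
Conditions: CuBr (20 mol%), DMAP (40 mol%), 4 Å MS, O2 (1 atm), CH2Cl2, 35 °C
Reagents that add atoms: none
Why: Chan–Lam–Evans-type oxidative C–O coupling of an alkenylboron reagent with a carboxylic acid (transmetalation to a copper carboxylate, oxidation to trivalent copper, C–O reductive elimination) is stereoretentive and should deliver the (E)-enol ester; ruthenium-catalysed anti-Markovnikov addition of the acid to the arylalkyne is not used because it gives mainly the (Z)-isomer.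

**Step 7**
Reactants: 2 2-hydroxy-4,6-bis(tert-butyldimethylsilyloxy)benzaldehyde; 10 (E)-enol gallate (1.3 equiv)
Product: 12 (2R,3S,4S)-5,7-bis(tert-butyldimethylsilyloxy)-2-[3,4-bis(tert-butyldimethylsilyloxy)phenyl]-4-hydroxychroman-3-yl 3,4,5-tris(tert-butyldimethylsilyloxy)benzoate, via gallate-bridged dioxolanylium cation 11 (not isolated)
Conditions: 3,3'-bis(2,4,6-triisopropylphenyl)-1,1'-binaphthyl-2,2'-diyl N-triflylphosphoramide (10 mol%, of the hand that gives (2R,3S,4S)-12), toluene, 4 Å MS, −40 → −20 °C; Et3N quench, chromatography on Et3N-deactivated silica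
Reagents that add atoms: none
Why: Proposed new method: the phosphoramide protonates the formyl oxygen of 2 while its P=O accepts the phenol O–H, giving a hydroxy-substituted ortho-quinone-methide-type cation whose C4, C4a, C8a and O1 act as heterodiene; 10 reacts as a β-acyloxystyrene, C3 bonding to C4 while charge builds at C2 (benzylic to ring B, bridged by the gallate carbonyl as cation 11), and O1 then closes ring C by 6-exo opening of that bridge at C2, the whole being an asynchronous inverse-demand hetero-[4+2] annulation. The closest known reactions are Brønsted-acid-catalysed, including chiral phosphoric-acid-catalysed, [4+2] annulations of salicylaldehyde-derived ortho-quinone methides and their oxocarbenium analogues with styrenes and enol ethers; an enol ester partner and a free aldehyde giving the 4-hydroxychroman directly have not been shown. C2 and C3 are set by the (E)-geometry of 10, because the C–C bond forms on one alkene face, the gallate bridges the other and O1 displaces it with inversion, which is a net suprafacial addition and gives 2,3-trans. C4 is set by the formyl oxygen being held syn to O1 (intramolecular hydrogen bond, peri silyloxy group at C5) while ring B approaches endo, which places the C4 hydroxyl cis to the exo gallate (3,4-cis, 2,4-trans). The absolute configuration is set by the chiral phosphoramidate, which is hydrogen-bonded to both oxygens of the cation and shields one of its faces. The step needs C3-to-C4 regiochemistry, secured by the para-silyloxy group of ring B being a far stronger donor than the ester oxygen, and it needs the new C4–OH not to ionise, secured by low temperature and low acid loading.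

**Step 8**
Reactants: 12 hepta-O-TBS flavan-3,4-diol 3-gallate
Product: 13 (2R,3S,4S)-2-(3,4-dihydroxyphenyl)-4,5,7-trihydroxychroman-3-yl 3,4,5-trihydroxybenzoate (2,3-trans-3,4-cis; target)
Conditions: Et3N·3HF (20 equiv), THF–MeCN, 0 °C → rt, Ar, dark; evaporation, Sephadex LH-20 (MeOH)
Reagents that add atoms: none
Why: Fluoride-mediated cleavage of aryl silyl ethers is fast, and the weakly acidic, non-basic reagent keeps the phenols protonated, so neither gallate migration from O3 to the cis O4 nor quinone-methide formation is base-triggered, while the low temperature limits acid ionisation at C4; the three stereocentres should be retained.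

**Compound list**
1 | 2,4,6-trihydroxybenzaldehyde | O=Cc1c(O)cc(O)cc1O | starting material
2 | 2-hydroxy-4,6-bis(tert-butyldimethylsilyloxy)benzaldehyde | O=Cc1c(O)cc(O[Si](C)(C)C(C)(C)C)cc1O[Si](C)(C)C(C)(C)C | intermediate
3 | gallic acid | O=C(O)c1cc(O)c(O)c(O)c1 | starting material
4 | tert-butyldimethylsilyl 3,4,5-tris(tert-butyldimethylsilyloxy)benzoate | CC(C)(C)[Si](C)(C)OC(=O)c1cc(O[Si](C)(C)C(C)(C)C)c(O[Si](C)(C)C(C)(C)C)c(O[Si](C)(C)C(C)(C)C)c1 | intermediate (not isolated)
5 | 3,4,5-tris(tert-butyldimethylsilyloxy)benzoic acid | O=C(O)c1cc(O[Si](C)(C)C(C)(C)C)c(O[Si](C)(C)C(C)(C)C)c(O[Si](C)(C)C(C)(C)C)c1 | intermediate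
6 | 3,4-dihydroxybenzaldehyde | O=Cc1ccc(O)c(O)c1 | starting material
7 | 3,4-bis(tert-butyldimethylsilyloxy)benzaldehyde | O=Cc1ccc(O[Si](C)(C)C(C)(C)C)c(O[Si](C)(C)C(C)(C)C)c1 | intermediate
8 | (E)-2-{2-[3,4-bis(tert-butyldimethylsilyloxy)phenyl]ethenyl}-4,4,5,5-tetramethyl-1,3,2-dioxaborolane | CC1(C)OB(/C=C/c2ccc(O[Si](C)(C)C(C)(C)C)c(O[Si](C)(C)C(C)(C)C)c2)OC1(C)C | intermediate
9 | (E)-2-[3,4-bis(tert-butyldimethylsilyloxy)phenyl]ethenylboronic acid | OB(O)/C=C/c1ccc(O[Si](C)(C)C(C)(C)C)c(O[Si](C)(C)C(C)(C)C)c1 | intermediate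
10 | (E)-2-[3,4-bis(tert-butyldimethylsilyloxy)phenyl]ethenyl 3,4,5-tris(tert-butyldimethylsilyloxy)benzoate | O=C(O/C=C/c1ccc(O[Si](C)(C)C(C)(C)C)c(O[Si](C)(C)C(C)(C)C)c1)c1cc(O[Si](C)(C)C(C)(C)C)c(O[Si](C)(C)C(C)(C)C)c(O[Si](C)(C)C(C)(C)C)c1 | intermediate
11 | 2-[3,4,5-tris(TBS-oxy)phenyl]-1,3-dioxolan-2-ylium cation, trans-4-[3,4-bis(TBS-oxy)phenyl]-5-{hydroxy[2-hydroxy-4,6-bis(TBS-oxy)phenyl]methyl}, as its phosphoramidate ion pair; configuration at flavan C3 and C4 as in 12, at C2 opposite (before inversion by O1) | Oc1cc(O[Si](C)(C)C(C)(C)C)cc(O[Si](C)(C)C(C)(C)C)c1[C@H](O)[C@@H]1OC(c2cc(O[Si](C)(C)C(C)(C)C)c(O[Si](C)(C)C(C)(C)C)c(O[Si](C)(C)C(C)(C)C)c2)=[O+][C@H]1c1ccc(O[Si](C)(C)C(C)(C)C)c(O[Si](C)(C)C(C)(C)C)c1 | intermediate (not isolated)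
12 | (2R,3S,4S)-5,7-bis(TBS-oxy)-2-[3,4-bis(TBS-oxy)phenyl]-4-hydroxychroman-3-yl 3,4,5-tris(TBS-oxy)benzoate | O=C(O[C@@H]1[C@@H](c2ccc(O[Si](C)(C)C(C)(C)C)c(O[Si](C)(C)C(C)(C)C)c2)Oc2cc(O[Si](C)(C)C(C)(C)C)cc(O[Si](C)(C)C(C)(C)C)c2[C@@H]1O)c1cc(O[Si](C)(C)C(C)(C)C)c(O[Si](C)(C)C(C)(C)C)c(O[Si](C)(C)C(C)(C)C)c1 | intermediate
13 | (2R,3S,4S)-2-(3,4-dihydroxyphenyl)-4,5,7-trihydroxychroman-3-yl 3,4,5-trihydroxybenzoate | O=C(O[C@@H]1[C@@H](c2ccc(O)c(O)c2)Oc2cc(O)cc(O)c2[C@@H]1O)c1cc(O)c(O)c(O)c1 | target

**Step count**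
Total: 8 steps. Longest linear sequence: 6 steps (6 → 7 → 8 → 9 → 10 → 12 → 13; steps 3, 4, 5, 6, 7, 8).

**Steps most likely to fail**

1. Step 7 (new method). The donor-stabilised aldehyde cation may be too weak an electrophile for the ester-deactivated styrene below the temperature at which the product ionises at C4. Facial or endo/exo control may be poor, the enol ester may oligomerise cationically, and the gallate may migrate from O3 to O4 through an orthoacid. The fallback sets out from 2 and 9 and returns at 12; it makes the same C3–C4 and O1–C2 bonds by established reactions.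
   - Heating 2 with 9 and dibenzylamine (dioxane, 90 °C; Petasis borono-Mannich addition, amine elimination, oxa-6π-electrocyclisation) should give racemic 2-[3,4-bis(TBS-oxy)phenyl]-5,7-bis(TBS-oxy)-2H-chromene F1.
   - Dihydroxylation with OsO4 (cat.) and N-methylmorpholine N-oxide, anti to the C2 aryl group, should give the 2,3-trans-3,4-cis diol in racemic form. Its (2R,3S,4S)-enantiomer, 5,7-bis(TBS-oxy)-2-[3,4-bis(TBS-oxy)phenyl]chroman-3,4-diol F2, is separated by preparative chromatography on a chiral stationary phase.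
   - Acylation of the equatorial 3-OH of F2 with 5 (EDC·HCl, DMAP, CH2Cl2, 0 °C) gives 12; the pseudo-axial benzylic 4-OH next to the C5 silyloxy group should react more slowly.

2. Step 6. Protodeboronation and oxidative homocoupling of the electron-rich alkenylboronic acid may outrun C–O bond formation, and the geometry may partly erode. The fallback sets out from 8 and 5 and returns at 10.
   - Oxidation of 8 (NaBO3·4H2O, THF–pH 7 buffer) gives [3,4-bis(TBS-oxy)phenyl]acetaldehyde F3.
   - Acid 5 is converted with (COCl)2 and catalytic DMF (CH2Cl2) into 3,4,5-tris(TBS-oxy)benzoyl chloride F4.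
   - O-Acylation of the enolate of F3 with F4 (Et3N, cat. DMAP, CH2Cl2, 0 °C) gives 10 as an E/Z mixture, from which the (E)-isomer is isolated on AgNO3-impregnated silica.

3. Step 8. The fluoride medium may trigger acid ionisation at C4 with self-condensation or gallate migration to the cis O4, the hindered silyl ethers may cleave incompletely, and the free polyphenol may oxidise on isolation. The fallback sets out from 1, 3 and 6 and returns at 13; it uses allyl ethers, removed under neutral conditions with zerovalent palladium.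
   - Allyl bromide/K2CO3 (DMF) converts 1 into 4,6-bis(allyloxy)-2-hydroxybenzaldehyde F5.
   - The same reagents convert 3 into allyl 3,4,5-tris(allyloxy)benzoate F6, which is saponified (NaOH, aq. MeOH) to 3,4,5-tris(allyloxy)benzoic acid F7.
   - They convert 6 into 3,4-bis(allyloxy)benzaldehyde F8.
   - The chemistry of steps 4 to 7 then gives (E)-alkenyl pinacol boronate F9, (E)-alkenylboronic acid F10, (E)-enol ester F11 and the hepta-O-allyl flavan-3,4-diol 3-gallate F12.
   - Pd(PPh3)4 (cat.) with N-methylaniline as allyl acceptor (THF, rt) removes the seven allyl groups to give 13.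

**Further compounds**
F1 | step 7 | racemic 2-[3,4-bis(tert-butyldimethylsilyloxy)phenyl]-5,7-bis(tert-butyldimethylsilyloxy)-2H-chromene | CC(C)(C)[Si](C)(C)Oc1ccc(C2C=Cc3c(O[Si](C)(C)C(C)(C)C)cc(O[Si](C)(C)C(C)(C)C)cc3O2)cc1O[Si](C)(C)C(C)(C)C
F2 | step 7 | (2R,3S,4S)-5,7-bis(tert-butyldimethylsilyloxy)-2-[3,4-bis(tert-butyldimethylsilyloxy)phenyl]chroman-3,4-diol (resolved from the racemate) | O[C@@H]1[C@@H](c2ccc(O[Si](C)(C)C(C)(C)C)c(O[Si](C)(C)C(C)(C)C)c2)Oc2cc(O[Si](C)(C)C(C)(C)C)cc(O[Si](C)(C)C(C)(C)C)c2[C@@H]1O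
F3 | step 6 | [3,4-bis(tert-butyldimethylsilyloxy)phenyl]acetaldehyde | O=CCc1ccc(O[Si](C)(C)C(C)(C)C)c(O[Si](C)(C)C(C)(C)C)c1
F4 | step 6 | 3,4,5-tris(tert-butyldimethylsilyloxy)benzoyl chloride | O=C(Cl)c1cc(O[Si](C)(C)C(C)(C)C)c(O[Si](C)(C)C(C)(C)C)c(O[Si](C)(C)C(C)(C)C)c1
F5 | step 8 | 4,6-bis(allyloxy)-2-hydroxybenzaldehyde | O=Cc1c(O)cc(OCC=C)cc1OCC=C
F6 | step 8 | allyl 3,4,5-tris(allyloxy)benzoate | C=CCOC(=O)c1cc(OCC=C)c(OCC=C)c(OCC=C)c1
F7 | step 8 | 3,4,5-tris(allyloxy)benzoic acid | O=C(O)c1cc(OCC=C)c(OCC=C)c(OCC=C)c1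
F8 | step 8 | 3,4-bis(allyloxy)benzaldehyde | O=Cc1ccc(OCC=C)c(OCC=C)c1
F9 | step 8 | (E)-2-{2-[3,4-bis(allyloxy)phenyl]ethenyl}-4,4,5,5-tetramethyl-1,3,2-dioxaborolane | CC1(C)OB(/C=C/c2ccc(OCC=C)c(OCC=C)c2)OC1(C)C
F10 | step 8 | (E)-2-[3,4-bis(allyloxy)phenyl]ethenylboronic acid | OB(O)/C=C/c1ccc(OCC=C)c(OCC=C)c1
F11 | step 8 | (E)-2-[3,4-bis(allyloxy)phenyl]ethenyl 3,4,5-tris(allyloxy)benzoate | O=C(O/C=C/c1ccc(OCC=C)c(OCC=C)c1)c1cc(OCC=C)c(OCC=C)c(OCC=C)c1
F12 | step 8 | (2R,3S,4S)-5,7-bis(allyloxy)-2-[3,4-bis(allyloxy)phenyl]-4-hydroxychroman-3-yl 3,4,5-tris(allyloxy)benzoate | O=C(O[C@@H]1[C@@H](c2ccc(OCC=C)c(OCC=C)c2)Oc2cc(OCC=C)cc(OCC=C)c2[C@@H]1O)c1cc(OCC=C)c(OCC=C)c(OCC=C)c1
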